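The seven-membered ring is closed at the bond between the ketone carbon C10 and the quaternary methyl-bearing carbon C1 (daucane numbering). The feature exploited is the tertiary carbinol C4 of the five-membered ring, read as a latent ketone: in a cyclopentenone (C4=O, C5=C1) C1 is an electrophilic β-carbon. An acyl radical at C10, generated from a (Z)-enoyl phenyl selenoester, adds to it 7-endo; one operation forms the ring, the quaternary centre C1 and the trans ring-fusion hydrogen at C5, both relayed from the single C6 silyloxy stereocentre. The precursor is a 2,3-disubstituted cyclopent-2-enone without isopropyl group; isopropyl addition to C4 and vanilloylation of O6 finish the synthesis.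

Key step: step 8

Remark: daucane numbering is used for the ring atoms throughout (C1 quaternary C–CH3, C2 and C3 ring CH2, C4 carbinol carbon, C5 ring-fusion CH, C6 ester-bearing CH, C7 CH2, C8=C9 alkene, C10 ketone). Compounds 1 and 16 and all reagents in the Conditions lines are taken as commercial.

Step 1
Reactants: 1 2-bromo-3-methylcyclopent-2-en-1-one
Product: 2 6-bromo-7-methyl-1,4-dioxaspiro[4.4]non-6-ene
Conditions: HOCH2CH2OH, p-TsOH (cat.), benzene, reflux, Dean–Stark
Reagents that add atoms: ethylene glycol (OCCO)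
Why: Acid-catalysed ketalisation with azeotropic removal of water masks the ketone so that the vinyl bromide can later be metallated; no stereocentre is formed.

Step 2
Reactants: 2 6-bromo-7-methyl-1,4-dioxaspiro[4.4]non-6-ene
Product: 4 7-methyl-1,4-dioxaspiro[4.4]non-6-ene-6-carbaldehyde, via vinyllithium 3 (not isolated)
Conditions: n-BuLi, THF, −78 °C; then DMF, −78 → 0 °C; aq. NH4Cl
Reagents that add atoms: N,N-dimethylformamide (CN(C)C=O)
Why: Bromine–lithium exchange gives an α-keto vinyl anion equivalent, which is formylated by DMF (Bouveault-type formylation) to install C6 as an aldehyde.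

Step 3
Reactants: 4 7-methyl-1,4-dioxaspiro[4.4]non-6-ene-6-carbaldehyde
Product: 6 (1R)-3-methyl-1-(7-methyl-1,4-dioxaspiro[4.4]non-6-en-6-yl)but-3-en-1-ol, via borinate ester 5 (not isolated)
Conditions: (+)-Ipc2BOMe, 2-methylallylmagnesium chloride, Et2O, 0 °C; then 4, −78 °C; then NaOH, H2O2, 0 °C → rt
Reagents that add atoms: 2-methylallylmagnesium chloride (C=C(C)C[Mg]Cl)
Why: Brown asymmetric methallylboration through a chair six-membered transition state; the isopinocampheyl groups derived from (−)-α-pinene should direct the methallyl group to the Re face of the aldehyde and set C6 as R by reagent control.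

Step 4
Reactants: 6 (1R)-3-methyl-1-(7-methyl-1,4-dioxaspiro[4.4]non-6-en-6-yl)but-3-en-1-ol
Product: 7 (1R)-3-methyl-1-(7-methyl-1,4-dioxaspiro[4.4]non-6-en-6-yl)but-3-en-1-yl prop-2-enoate
Conditions: acryloyl chloride, Et3N, DMAP (cat.), CH2Cl2, −20 → 0 °C
Reagents that add atoms: acryloyl chloride (C=CC(=O)Cl)
Why: O-Acylation of the secondary alcohol supplies C9 and C10 and the second alkene for metathesis; C6 is untouched.

Step 5
Reactants: 7 (1R)-3-methyl-1-(7-methyl-1,4-dioxaspiro[4.4]non-6-en-6-yl)but-3-en-1-yl prop-2-enoate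
Product: 8 (6R)-4-methyl-6-(7-methyl-1,4-dioxaspiro[4.4]non-6-en-6-yl)-5,6-dihydro-2H-pyran-2-one
Conditions: second-generation Grubbs catalyst (H2IMes)(PCy3)Cl2Ru=CHPh (5 mol %), toluene, 80 °C, 0.01 M
Reagents that add atoms: none
Why: Ring-closing metathesis of the acrylate with the 1,1-disubstituted alkene releases ethene and, because the new C8=C9 bond lies in a six-membered ring, fixes C7 and C10 cis (the Z geometry the later ring closure needs); the tetrasubstituted ring alkene is inert.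

Step 6
Reactants: 8 (6R)-4-methyl-6-(7-methyl-1,4-dioxaspiro[4.4]non-6-en-6-yl)-5,6-dihydro-2H-pyran-2-one
Product: 11 (2Z,5R)-5-[(tert-butyldimethylsilyl)oxy]-3-methyl-5-(2-methyl-5-oxocyclopent-1-en-1-yl)pent-2-enoic acid, via lithium hydroxy carboxylate 9 (not isolated), via bis-silyl ketal 10 (not isolated)
Conditions: LiOH, THF/H2O, rt; evaporate; TBSOTf, 2,6-lutidine, CH2Cl2, −78 → 0 °C; then 10% aq. oxalic acid, THF, rt
Reagents that add atoms: lithium hydroxide ([Li+].[OH-]); tert-butyldimethylsilyl trifluoromethanesulfonate (CC(C)(C)[Si](C)(C)OS(=O)(=O)C(F)(F)F); water (O)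
Why: Saponification opens the lactone without touching the ring-defined Z alkene, the silyl triflate should cap the C6 hydroxyl faster than the hydroxy acid can relactonise, and dilute aqueous acid then hydrolyses the labile silyl ester and the dioxolane while the hindered secondary silyl ether survives (ester hydrolysis, O-silylation, ketal hydrolysis).

Step 7
Reactants: 11 (2Z,5R)-5-[(tert-butyldimethylsilyl)oxy]-3-methyl-5-(2-methyl-5-oxocyclopent-1-en-1-yl)pent-2-enoic acid
Product: 12 Se-phenyl (2Z,5R)-5-[(tert-butyldimethylsilyl)oxy]-3-methyl-5-(2-methyl-5-oxocyclopent-1-en-1-yl)pent-2-eneselenoate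
Conditions: (PhSe)2, Bu3P, CH2Cl2, 0 °C → rt
Reagents that add atoms: diphenyl diselenide (c1ccc(cc1)[Se][Se]c1ccccc1)
Why: Phosphine-mediated redox condensation (acyloxyphosphonium captured by selenolate) converts the acid into the phenyl selenoester, the standard acyl-radical precursor, under neutral conditions that leave the Z alkene, the enone and the silyl ether intact.

Step 8
Reactants: 12 Se-phenyl (2Z,5R)-5-[(tert-butyldimethylsilyl)oxy]-3-methyl-5-(2-methyl-5-oxocyclopent-1-en-1-yl)pent-2-eneselenoate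
Product: 13 (3aS,8R,8aS)-8-[(tert-butyldimethylsilyl)oxy]-3a,6-dimethyl-2,3,3a,7,8,8a-hexahydroazulene-1,4-dione
Conditions: (Me3Si)3SiH (1.3 equiv, syringe pump), AIBN (0.3 equiv), benzene, 80 °C, 0.005 M
Reagents that add atoms: none
Why: A silyl radical abstracts the phenylselanyl group of 12 to give a Z-configured α,β-unsaturated acyl radical at C10, which adds to C1, the β-carbon of the cyclopentenone, and the resulting α-keto radical at C5 takes a hydrogen atom from the silane. The closest known reaction type is the acyl-radical cyclisation of phenyl selenoesters onto alkenes and enones (Giese-type addition). The seven-membered ring closes in the 7-endo-trig mode. C1 is controlled by the C6 stereocentre: to avoid allylic strain and dipole repulsion with the C4 carbonyl, the C6–H bond should lie in the enone plane and the C6–OSi bond perpendicular to it, so the chain reaches C1 from the face opposite the silyloxy group and the C1 methyl ends cis to O6. C5 is set when the bulky silane delivers hydrogen to the planar radical from the face away from both the C1 methyl and the silyloxy group, which gives the trans ring fusion. The step needs 7-endo attack at C1 over 6-exo attack at C5 and over simple reduction; this is secured by polarity matching (nucleophilic acyl radical, electrophilic β-carbon, stabilised α-keto radical), by the Z geometry carried over from the lactone, and by slow addition of the slow hydrogen donor (Me3Si)3SiH at high dilution.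

Step 9
Reactants: 13 (3aS,8R,8aS)-8-[(tert-butyldimethylsilyl)oxy]-3a,6-dimethyl-2,3,3a,7,8,8a-hexahydroazulene-1,4-dione
Product: 14 (1R,3aS,8R,8aS)-8-[(tert-butyldimethylsilyl)oxy]-1-hydroxy-3a,6-dimethyl-1-(propan-2-yl)-2,3,3a,7,8,8a-hexahydroazulen-4(1H)-one
Conditions: i-PrMgCl, CeCl3 (anhydrous), THF, −78 °C; aq. NH4Cl
Reagents that add atoms: isopropylmagnesium chloride (CC(C)[Mg]Cl)
Why: Organocerium 1,2-addition should select the cyclopentanone C4 over the conjugated C10 ketone, which is flanked by the quaternary C1, and should come from the face anti to the C6 substituent on C5 and to the C1 methyl, setting C4 with the hydroxyl cis to that methyl.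

Step 10
Reactants: 14 (1R,3aS,8R,8aS)-8-[(tert-butyldimethylsilyl)oxy]-1-hydroxy-3a,6-dimethyl-1-(propan-2-yl)-2,3,3a,7,8,8a-hexahydroazulen-4(1H)-one
Product: 15 (1R,3aS,8R,8aS)-1,8-dihydroxy-3a,6-dimethyl-1-(propan-2-yl)-2,3,3a,7,8,8a-hexahydroazulen-4(1H)-one
Conditions: HF·pyridine, pyridine, THF, 0 °C → rt
Reagents that add atoms: none
Why: Fluoride-mediated desilylation under buffered, non-basic conditions frees the C6 hydroxyl without base-induced elimination next to the enone or ionisation of the tertiary alcohol.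

Step 11
Reactants: 16 4-hydroxy-3-methoxybenzoic acid (vanillic acid)
Product: 18 4-[(tert-butyldimethylsilyl)oxy]-3-methoxybenzoic acid, via bis-silyl derivative 17 (not isolated)
Conditions: TBSCl (2.5 equiv), imidazole, DMF, rt; then AcOH/THF/H2O, rt
Reagents that add atoms: tert-butyldimethylsilyl chloride (CC(C)(C)[Si](C)(C)Cl)
Why: Exhaustive silylation followed by selective hydrolysis of the labile silyl ester leaves the phenol protected, so that the acid cannot acylate itself in the next step.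

Step 12
Reactants: 15 (1R,3aS,8R,8aS)-1,8-dihydroxy-3a,6-dimethyl-1-(propan-2-yl)-2,3,3a,7,8,8a-hexahydroazulen-4(1H)-one; 18 4-[(tert-butyldimethylsilyl)oxy]-3-methoxybenzoic acid
Product: 20 (1R,3aS,8R,8aS)-1-hydroxy-3a,6-dimethyl-4-oxo-1-(propan-2-yl)-1,2,3,3a,4,7,8,8a-octahydroazulen-8-yl 4-[(tert-butyldimethylsilyl)oxy]-3-methoxybenzoate, via mixed anhydride 19 (not isolated)
Conditions: 18, 2,4,6-trichlorobenzoyl chloride, Et3N, THF, rt; then 15, DMAP, toluene, rt
Reagents that add atoms: none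
Why: Yamaguchi esterification acylates the hindered secondary C6 hydroxyl with retention, while the tertiary C4 hydroxyl is too hindered to react.

Step 13
Reactants: 20 (1R,3aS,8R,8aS)-1-hydroxy-3a,6-dimethyl-4-oxo-1-(propan-2-yl)-1,2,3,3a,4,7,8,8a-octahydroazulen-8-yl 4-[(tert-butyldimethylsilyl)oxy]-3-methoxybenzoate
Product: 21 (1R,3aS,8R,8aS)-1-hydroxy-3a,6-dimethyl-4-oxo-1-(propan-2-yl)-1,2,3,3a,4,7,8,8a-octahydroazulen-8-yl 4-hydroxy-3-methoxybenzoate
Conditions: Bu4NF, AcOH, THF, 0 °C
Reagents that add atoms: none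
Why: Buffered fluoride cleaves the aryl silyl ether selectively; the acetic acid buffer suppresses vinylogous β-elimination of the vanillate from the enone.

Compound list
1 | 2-bromo-3-methylcyclopent-2-en-1-one | CC1=C(Br)C(=O)CC1 | starting material
2 | 6-bromo-7-methyl-1,4-dioxaspiro[4.4]non-6-ene | CC1=C(Br)C2(CC1)OCCO2 | intermediate
3 | (7-methyl-1,4-dioxaspiro[4.4]non-6-en-6-yl)lithium | [Li]C1=C(C)CCC12OCCO2 | intermediate
4 | 7-methyl-1,4-dioxaspiro[4.4]non-6-ene-6-carbaldehyde | CC1=C(C=O)C2(CC1)OCCO2 | intermediate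
5 | diisopinocampheylborinate ester of 6 | C=C(C)C[C@@H](OB([C@H]1C[C@H]2C[C@@H]([C@@H]1C)C2(C)C)[C@H]1C[C@H]2C[C@@H]([C@@H]1C)C2(C)C)C1=C(C)CCC13OCCO3 | intermediate
6 | (1R)-3-methyl-1-(7-methyl-1,4-dioxaspiro[4.4]non-6-en-6-yl)but-3-en-1-ol | C=C(C)C[C@@H](O)C1=C(C)CCC12OCCO2 | intermediate
7 | (1R)-3-methyl-1-(7-methyl-1,4-dioxaspiro[4.4]non-6-en-6-yl)but-3-en-1-yl prop-2-enoate | C=CC(=O)O[C@H](CC(C)=C)C1=C(C)CCC12OCCO2 | intermediate
8 | (6R)-4-methyl-6-(7-methyl-1,4-dioxaspiro[4.4]non-6-en-6-yl)-5,6-dihydro-2H-pyran-2-one | CC1=CC(=O)O[C@H](C1)C2=C(C)CCC23OCCO3 | intermediate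
9 | lithium (2Z,5R)-5-hydroxy-3-methyl-5-(7-methyl-1,4-dioxaspiro[4.4]non-6-en-6-yl)pent-2-enoate | [Li+].[O-]C(=O)/C=C(/C)C[C@@H](O)C1=C(C)CCC12OCCO2 | intermediate
10 | tert-butyldimethylsilyl (2Z,5R)-5-[(tert-butyldimethylsilyl)oxy]-3-methyl-5-(7-methyl-1,4-dioxaspiro[4.4]non-6-en-6-yl)pent-2-enoate | CC(C)(C)[Si](C)(C)OC(=O)/C=C(/C)C[C@@H](O[Si](C)(C)C(C)(C)C)C1=C(C)CCC12OCCO2 | intermediate
11 | (2Z,5R)-5-[(tert-butyldimethylsilyl)oxy]-3-methyl-5-(2-methyl-5-oxocyclopent-1-en-1-yl)pent-2-enoic acid | OC(=O)/C=C(/C)C[C@@H](O[Si](C)(C)C(C)(C)C)C1=C(C)CCC1=O | intermediate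
12 | Se-phenyl (2Z,5R)-5-[(tert-butyldimethylsilyl)oxy]-3-methyl-5-(2-methyl-5-oxocyclopent-1-en-1-yl)pent-2-eneselenoate | O=C([Se]c1ccccc1)/C=C(/C)C[C@@H](O[Si](C)(C)C(C)(C)C)C1=C(C)CCC1=O | intermediate
13 | (3aS,8R,8aS)-8-[(tert-butyldimethylsilyl)oxy]-3a,6-dimethyl-2,3,3a,7,8,8a-hexahydroazulene-1,4-dione (daucane 1S,5S,6R) | CC(C)(C)[Si](C)(C)O[C@@H]1CC(C)=CC(=O)[C@@]2(C)CCC(=O)[C@H]12 | intermediate
14 | (1R,3aS,8R,8aS)-8-[(tert-butyldimethylsilyl)oxy]-1-hydroxy-3a,6-dimethyl-1-(propan-2-yl)-2,3,3a,7,8,8a-hexahydroazulen-4(1H)-one | CC(C)(C)[Si](C)(C)O[C@@H]1CC(C)=CC(=O)[C@@]2(C)CC[C@@](O)(C(C)C)[C@H]12 | intermediate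
15 | (1R,3aS,8R,8aS)-1,8-dihydroxy-3a,6-dimethyl-1-(propan-2-yl)-2,3,3a,7,8,8a-hexahydroazulen-4(1H)-one | O[C@@H]1CC(C)=CC(=O)[C@@]2(C)CC[C@@](O)(C(C)C)[C@H]12 | intermediate
16 | 4-hydroxy-3-methoxybenzoic acid (vanillic acid) | COc1cc(C(=O)O)ccc1O | starting material
17 | tert-butyldimethylsilyl 4-[(tert-butyldimethylsilyl)oxy]-3-methoxybenzoate | COc1cc(C(=O)O[Si](C)(C)C(C)(C)C)ccc1O[Si](C)(C)C(C)(C)C | intermediate
18 | 4-[(tert-butyldimethylsilyl)oxy]-3-methoxybenzoic acid | COc1cc(C(=O)O)ccc1O[Si](C)(C)C(C)(C)C | intermediate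
19 | 4-[(tert-butyldimethylsilyl)oxy]-3-methoxybenzoic 2,4,6-trichlorobenzoic anhydride | COc1cc(C(=O)OC(=O)c2c(Cl)cc(Cl)cc2Cl)ccc1O[Si](C)(C)C(C)(C)C | intermediate
20 | (1R,3aS,8R,8aS)-1-hydroxy-3a,6-dimethyl-4-oxo-1-(propan-2-yl)-1,2,3,3a,4,7,8,8a-octahydroazulen-8-yl 4-[(tert-butyldimethylsilyl)oxy]-3-methoxybenzoate | COc1cc(C(=O)O[C@@H]2CC(C)=CC(=O)[C@@]3(C)CC[C@@](O)(C(C)C)[C@H]23)ccc1O[Si](C)(C)C(C)(C)C | intermediate
21 | (1R,3aS,8R,8aS)-1-hydroxy-3a,6-dimethyl-4-oxo-1-(propan-2-yl)-1,2,3,3a,4,7,8,8a-octahydroazulen-8-yl 4-hydroxy-3-methoxybenzoate | COc1cc(C(=O)O[C@@H]2CC(C)=CC(=O)[C@@]3(C)CC[C@@](O)(C(C)C)[C@H]23)ccc1O | target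

Total step count: 13. Longest linear sequence: 12 (steps 1–10, 12 and 13; step 11 prepares the acid fragment).

Steps most likely to fail

Step 8. Hydrogen transfer to the acyl radical (from the silane, or by a 1,5-shift from C6–H) may outrun the slow 7-endo attack on the fully substituted C1, and the attack may be shared between both faces of C1. The fallback sets out from 12 and returns at 13. Reduction of 12 with Bu3SnH and catalytic Pd(PPh3)4 would give (2Z,5R)-5-[(tert-butyldimethylsilyl)oxy]-3-methyl-5-(2-methyl-5-oxocyclopent-1-en-1-yl)pent-2-enal F1. An intramolecular Stetter reaction of F1 (triazolium carbene precatalyst, i-Pr2NEt, toluene) would then form the same C1–C10 bond by polar acyl-anion conjugate addition, in which no hydrogen donor competes, and deliver 13.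

Step 9. The hindered C4 ketone may be enolised or reduced by the secondary organometallic instead of undergoing addition, and some attack at C10 may compete. The fallback sets out from 13 and returns at 14. The smaller sp2 nucleophile 2-propenylmagnesium bromide with CeCl3 (THF, −78 °C) would give (1S,3aS,8R,8aS)-8-[(tert-butyldimethylsilyl)oxy]-1-hydroxy-3a,6-dimethyl-1-(prop-1-en-2-yl)-2,3,3a,7,8,8a-hexahydroazulen-4(1H)-one F2. Hydrogenation of its 1,1-disubstituted alkene with H2 and RhCl(PPh3)3 in benzene, which leaves the trisubstituted enone alone, would give 14.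

Step 6. Relactonisation of the hydroxy carboxylate or of its silyl ester may outrun O-silylation and return the lactone. The fallback sets out from 8 and returns at 11. Aminolysis of 8 with MeNH(OMe)·HCl and Me3Al (CH2Cl2) would give (2Z,5R)-5-hydroxy-N-methoxy-N,3-dimethyl-5-(7-methyl-1,4-dioxaspiro[4.4]non-6-en-6-yl)pent-2-enamide F3, an amide that does not readily relactonise. Silylation (TBSCl, imidazole, DMF) would give (2Z,5R)-5-[(tert-butyldimethylsilyl)oxy]-N-methoxy-N,3-dimethyl-5-(7-methyl-1,4-dioxaspiro[4.4]non-6-en-6-yl)pent-2-enamide F4. Reduction with i-Bu2AlH (THF, −78 °C) would give (2Z,5R)-5-[(tert-butyldimethylsilyl)oxy]-3-methyl-5-(7-methyl-1,4-dioxaspiro[4.4]non-6-en-6-yl)pent-2-enal F5. Pinnick oxidation (NaClO2, NaH2PO4, 2-methylbut-2-ene, t-BuOH/H2O) would give (2Z,5R)-5-[(tert-butyldimethylsilyl)oxy]-3-methyl-5-(7-methyl-1,4-dioxaspiro[4.4]non-6-en-6-yl)pent-2-enoic acid F6, and 10% aq. oxalic acid in THF would remove the dioxolane to give 11.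

Further compounds
F1 | step 8 | (2Z,5R)-5-[(tert-butyldimethylsilyl)oxy]-3-methyl-5-(2-methyl-5-oxocyclopent-1-en-1-yl)pent-2-enal | O=C/C=C(/C)C[C@@H](O[Si](C)(C)C(C)(C)C)C1=C(C)CCC1=O
F2 | step 9 | (1S,3aS,8R,8aS)-8-[(tert-butyldimethylsilyl)oxy]-1-hydroxy-3a,6-dimethyl-1-(prop-1-en-2-yl)-2,3,3a,7,8,8a-hexahydroazulen-4(1H)-one | CC(C)(C)[Si](C)(C)O[C@@H]1CC(C)=CC(=O)[C@@]2(C)CC[C@@](O)(C(C)=C)[C@H]12
F3 | step 6 | (2Z,5R)-5-hydroxy-N-methoxy-N,3-dimethyl-5-(7-methyl-1,4-dioxaspiro[4.4]non-6-en-6-yl)pent-2-enamide | CON(C)C(=O)/C=C(/C)C[C@@H](O)C1=C(C)CCC12OCCO2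
F4 | step 6 | (2Z,5R)-5-[(tert-butyldimethylsilyl)oxy]-N-methoxy-N,3-dimethyl-5-(7-methyl-1,4-dioxaspiro[4.4]non-6-en-6-yl)pent-2-enamide | CON(C)C(=O)/C=C(/C)C[C@@H](O[Si](C)(C)C(C)(C)C)C1=C(C)CCC12OCCO2
F5 | step 6 | (2Z,5R)-5-[(tert-butyldimethylsilyl)oxy]-3-methyl-5-(7-methyl-1,4-dioxaspiro[4.4]non-6-en-6-yl)pent-2-enal | O=C/C=C(/C)C[C@@H](O[Si](C)(C)C(C)(C)C)C1=C(C)CCC12OCCO2
F6 | step 6 | (2Z,5R)-5-[(tert-butyldimethylsilyl)oxy]-3-methyl-5-(7-methyl-1,4-dioxaspiro[4.4]non-6-en-6-yl)pent-2-enoic acid | OC(=O)/C=C(/C)C[C@@H](O[Si](C)(C)C(C)(C)C)C1=C(C)CCC12OCCO2
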